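All runs were computed with constants of no real substance.

- A leftover started this: at 10.0 d the blue run still held incoming ligand by my count, 14.8% of the starting complex charged, if I counted every missing percent as complex with two exchanged.

| setting | blue | flask |
|---|---|---|
| starting complex | 1.9 M | 1.9 M |
| incoming ligand | 0.55 equiv | 1.10 equiv |
| remark | run made earlier |  |
| time |  | 15 d |

blue run (percent of the starting complex charged)

| time / d | complex with one exchanged / % | starting complex / % |
|---|---|---|
| 0.167 | 6.6 | 93.6 |
| 0.625 | 12.5 | 82.2 |
| 2.50 | 13.0 | 75.4 |
| 10.0 | 9.2 | 75.3 |

(scatter of a reading: 0.5 percentage points)

- the numbers in the tables scatter with a standard deviation of 0.5 percentage points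
- no earlier run changes the charge of incoming ligand; that part of a forecast is a guess

* the moment within 15 d at which there is most complex with one exchanged
* the amount of complex with one exchanged, in percent of the starting complex charged, at that time

- That count gave 0.332 for the exchange quotient Q, a reaction quotient, c(complex with one exchanged)·c(leaving ligand)/(c(starting complex)·c(incoming ligand)); a swap without preference has Q = 1, and this reading stood lower.
- First rung: the first reading of the blue run, scaled to the asked flask's ligand, gave my estimate of 0.904 d for the forward half-life of starting complex.
- Next rung: the blue run's readings of complex with one exchanged were highest at 0.625 d and 2.50 d, so, scaling time by the ligand charge, I put the asked flask's peak between 0.312 d and 1.25 d.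
- Last rung: in the blue run, starting complex read 75.4% and then 75.3%, while complex with one exchanged fell to 9.2%.
- Reckoned with the first exchange alone, Q gave me a ceiling for complex with one exchanged: 26.4% for the blue run and 38.3% for the asked flask.
- The blue run's highest reading was 49.2% of its ceiling, and carrying that share over, which was a guess, I expected 18.8% in the asked flask.
- The forecast said 22% (17% to 28%) at 1.3 d (0.6 d to 3 d), more than my figure, holding that “released ligand is probably driving the reverse reactions”.
- The asked flask gave 19.4% at 0.679 d, which is 50.7% of my reckoned ceiling.

    complex with one exchanged + incoming ligand ⇌ leaving ligand + complex with two exchanged (K = 3.14, k = 0.0221 M⁻¹ h⁻¹)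
    complex with one exchanged ⇌ isomer of the product (K = 0.250, k = 0.0345 h⁻¹)
    starting complex + incoming ligand ⇌ leaving ligand + complex with one exchanged (K = 0.258, k = 0.0183 M⁻¹ h⁻¹)

- The asked flask with 0.280 equiv of incoming ligand instead, a neighbouring flask, had a reckoned ceiling of 17.2% by the same Q, and the blue share of that came to 8.46%; its simulated best was 10.7%, which is 62.2% of the ceiling.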